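The percentage of the charge that has become product is what stays put between these runs: at 3.00 min the amber run shows 82.0% and the green run 82.5%, though green holds 4.00 times the charge.

the same everywhere: capture agent 0.213 M

| run | starting material | remark | time |
|---|---|---|---|
| amber | 0.35 M (fed, over 12 s) | run made earlier |  |
| green | 1.4 M (fed, over 12 s) | run made earlier |  |
| flask | 0.71 M (fed, over 12 s) |  | 4.0 min |

| run | time / min | product / % | starting material / % |
|---|---|---|---|
| amber | 0.500 | 26.0 | 44.7 |
| amber | 1.00 | 48.6 | 27.8 |
| amber | 1.33 | 61.7 | 22.2 |
| amber | 2.00 | 72.6 | 11.3 |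
| amber | 2.50 | 79.4 | 7.4 |
| amber | 3.00 | 82.0 | 4.3 |
| green | 0.250 | 7.4 | 56.3 |
| green | 0.417 | 20.3 | 47.9 |
| green | 0.667 | 35.3 | 38.2 |
| green | 0.833 | 42.0 | 32.2 |
| green | 1.33 | 59.4 | 22.2 |
| green | 2.00 | 71.6 | 10.6 |
| green | 3.00 | 82.5 | 4.8 |

(each reading ± 1 percentage point)



- amount of product in percent of the starting material charged, at 50 s, 2.0 min and 4.0 min

My decision concerns the flask: do I keep c(starting material) at 0.71 M and stop at 4.0 min? The charge did not move the percentages beyond about 2.3 percentage points at any shared time, so I keep it and look at time instead. The end state I expect is a charge turned into product, so I follow the remainder, the percentage not yet product. Averaged over both runs, it stands at 27.9% at 2.00 min and 17.7% at 3.00 min. Between those two times that is an average fractional loss of 0.452 min⁻¹ per unit time, the remainder rate. It is a reading over one interval and no constant of the curve: the amber run from 1.00 min to 2.00 min reads 0.629 min⁻¹, faster than that.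

If I assume that the rate holds on to 4.0 min, my estimate of the remainder in the flask is 11.3%, so my own figure is 88.7% product. That is enough, so I stop there. For the earlier times I read the curve: green gives 42.0% at 50 s, and the two runs average 72.1% at 2.0 min.

The forecast says 41.5%, 72% and 88%, on the grounds that “the course is therefore concentration-independent, effectively first-order”. Its last figure lies below mine.

The flask gives 42.3%, 72.9% and 88.0%.

    starting material ⇌ intermediate A (K = 0.610, k = 0.420 s⁻¹)
    intermediate C → intermediate D (k = 0.00550 s⁻¹)
    intermediate B ⇌ intermediate C (K = 0.610, k = 0.0100 s⁻¹)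
    intermediate A → intermediate B (k = 0.00460 s⁻¹)
    intermediate D → product (k = 0.0420 s⁻¹)
    intermediate A → product (k = 0.0360 s⁻¹)
    capture agent + intermediate C → trapped intermediate (k = 0.00890 L mol⁻¹ s⁻¹)

From 2.0 min to 4.0 min the remainder in the flask shrinks at 0.407 min⁻¹, less than the 0.452 min⁻¹ I read. Part of what is missing at 4.0 min is held back by the step from intermediate A to intermediate B: without that step the flask reaches 95.6%, and a run ten times as long reaches 97.2%. With c(starting material) at 1.42 M, the remainder rate again gives 88.7%, and that simulated run gives 88.0%.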